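The runs stem from a simulated flask for substances that don't exist; the scatter is artificial.

I started from the last rows.

| flask | Sbt | Ptn | time |
|---|---|---|---|
| zeta | 0.120 M | 0.144 M |  |
| delta | 0.120 M | 0.430 M |  |
| beta | 0.240 M | 0.144 M |  |
| alpha | 0.550 M | 0.144 M | 3.4 h |

- zeta run (time / h: [Pdt] / M): 0.14: 0.0012; 0.23: 0.0031; 0.40: 0.0059; 0.68: 0.0111; 1.2: 0.0168; 2.0: 0.0219; 3.4: 0.0246
- delta run (time / h: [Pdt] / M): 0.14: 0.0041; 0.23: 0.0083; 0.40: 0.0158; 0.68: 0.0291; 1.2: 0.0429; 2.0: 0.0526; 3.4: 0.0561
- beta run (time / h: [Pdt] / M): 0.14: 0.0025; 0.23: 0.0055; 0.40: 0.0116; 0.68: 0.0208; 1.2: 0.0323; 2.0: 0.0402; 3.4: 0.0436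

(standard deviation of a reading: 4 × 10⁻⁴ M)

* reaction order in [Sbt] at the outset, round the charge of the zeta run, defined at two percent of the Sbt turned into Pdt (one fixed amount of Pdt, the same in the runs compared)
* reaction order in [Ptn] at the outset, round the charge of the zeta run, defined at two percent of the Sbt turned into Pdt
* Pdt in the alpha run at 3.4 h, as a share of the Sbt charged

- Overall: Sbt + Ptn -> Pdt.
- Constant volume, constant temperature.
- "The second partner" is Ptn.
- An order is taken over about fifteen percent of the charge, up and down.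

At 3.4 h zeta had made 20.5% of its Sbt charge, delta 46.7% and beta 18.2%, so the share itself differed from run to run, and I looked for a figure that held steadier. For beta I divided the Pdt of the last reading by the Sbt charge less that Pdt times the Ptn charge less that Pdt, which gave a reading of 2.21 M⁻¹, and I called this the stall quotient. Zeta read 2.16 M⁻¹ and delta 2.35 M⁻¹, though delta held 0.430 M of Ptn against 0.144 M in zeta. Alpha was asked at that same time, and it shares its Ptn charge with beta, so I carried beta's quotient over. But in alpha Ptn is the limiting reagent, its charge being 26.2% of the Sbt charge. Solving the quotient for alpha, I reckoned Pdt at 13.4% of the Sbt charge, about half of what that Ptn charge allows.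

The forecast gave 13.7% for alpha, higher than mine, with orders at the outset round the zeta charge of 0.8 in Sbt and 0.8 in Ptn, and it judged the stop in its own words as “this is equilibrium rather than catalyst death”.

The alpha flask gave Pdt at 14.3% of its Sbt charge at 3.4 h, and the orders at the outset round the zeta charge came to 0.74 in Sbt and 0.73 in Ptn.

    Sbt + Ptn ⇌ Imd (2.275 M⁻¹ h⁻¹, 0.4212 h⁻¹)
    Imd → Pdt (3.852 h⁻¹)
    Ptn → Q (0.4752 h⁻¹)
    Sbt → G (0.6084 h⁻¹)

In these steps no arrow leaves Pdt, while Sbt goes to G with a rate constant of 0.608 h⁻¹ and Ptn to Q with one of 0.475 h⁻¹. Alpha's share put into the stall quotient gives 2.55 M⁻¹, higher than the 2.21 M⁻¹ read from beta, and alpha's share stands 0.90 percentage points of its Sbt charge above my reckoning. The delta run at 0.702 h, with Pdt at a quarter of its Sbt charge, stood at a quotient of 0.833 M⁻¹.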